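**Plan**

- Retrosynthesis: cut the tert-butyl-masked acid, then the pyran O-2–C-3 bond (closure of a C-8a formyl enol onto a C-4a alkyne), then C-4a–C≡ (Sonogashira on the enol triflate of a cyclohexane-1,3-dione). C-5 is then taken out of the carbocycle to give a five-membered acyloin, which is cut at C-6–C-7 (benzoin) and C-8–C-8a (Michael) back to the acetoacetate of the side-chain alcohol.
- Forward: alcohol → acetoacetate → Michael adduct → cyclopentanone (C-6, C-7, C-8, C-8a, C-4a) → Rubottom oxidation, silylation, cyclopropanation → ring expansion to the six-membered 1,3-dione (C-5 inserted) → triflate, side chain → pyran ring → free acid.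
- Enabling feature: in the carbocycle, C-6=O and C-4a (the carbon carrying pyran C-4) stand 1,3 across the CH C-5. That is a cyclohexane-1,3-dione pattern, the one-carbon homologue of a cyclopentane acyloin. C-7 is quaternary, so the cyclopentanone can be oxidised and enolised only toward C-4a.
- Stereochemistry: C-4′ comes from (S)-1-bromo-2-methylbutane and C-2′ from an enzymatic reduction. C-8a is a temporary centre set by iminium catalysis and erased when the pyran forms. C-7 is set by the chiral carbene in the benzoin step, and C-8 by dynamic epimerisation of the β-keto ester in the same step. The ring expansion touches no stereocentre.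

Key step: step 8

Remark: the catalyst antipode named in step 4 is that expected from the usual facial models, and step 5 calls for the one that gives 11; the opposite antipodes are equally available.

**Route**

Step 1
Reactants: 1 (S)-1-bromo-2-methylbutane; 2 N-methoxy-N-methylacetamide
Product: 4 (S)-4-methylhexan-2-one, via Grignard reagent 3 (not isolated)
Conditions: Mg, THF, reflux; then 2, THF, 0 °C; 1 M HCl
Reagents that add atoms: none
Why: Grignard acylation with a Weinreb amide should stop at the ketone through the chelated tetrahedral magnesium adduct, and the stereocentre of 1 is not at the reacting carbon and is kept.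

Step 2
Reactants: 4 (S)-4-methylhexan-2-one
Product: 5 (2S,4S)-4-methylhexan-2-ol
Conditions: alcohol dehydrogenase ADH-A (Rhodococcus ruber) or another (S)-selective ketoreductase, NAD+ (cat.), iPrOH/phosphate buffer pH 7.5, 30 °C
Reagents that add atoms: none
Why: enzymatic transfer hydrogenation of a methyl ketone with Prelog selectivity should deliver hydride to one carbonyl face under catalyst control and give the 2S carbinol regardless of the remote 4S centre.

Step 3
Reactants: 5 (2S,4S)-4-methylhexan-2-ol; 6 2,2,6-trimethyl-4H-1,3-dioxin-4-one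
Product: 8 (2S,4S)-4-methylhexan-2-yl 3-oxobutanoate, via acetylketene 7 (not isolated)
Conditions: xylene, 135 °C, acetone distilled off
Reagents that add atoms: none
Why: thermal retro-hetero-Diels–Alder cleavage of the dioxinone releases acetylketene, which the secondary alcohol traps (acetoacetylation) without touching its C–O bond, so the carbinol configuration is retained.

Step 4
Reactants: 8 (2S,4S)-4-methylhexan-2-yl 3-oxobutanoate; 9 (E)-4,4-dimethoxybut-2-enal
Product: 10 (2S,4S)-4-methylhexan-2-yl (3S)-2-acetyl-3-(dimethoxymethyl)-5-oxopentanoate (C-2 epimers)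
Conditions: (R)-α,α-diphenylprolinol trimethylsilyl ether (10 mol%), PhCO2H (10 mol%), toluene, 0 °C to rt
Reagents that add atoms: none
Why: iminium-ion catalysed Michael addition of a β-keto ester to an enal (Jørgensen–Hayashi type) in which the silyloxydiphenylmethyl group shields one face of the (E)-iminium ion and sets C-3 (the future C-8a), while C-2 stays epimerisable and the adduct should sit partly as its cyclic hemiacetal.

Step 5
Reactants: 10 (2S,4S)-4-methylhexan-2-yl (3S)-2-acetyl-3-(dimethoxymethyl)-5-oxopentanoate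
Product: 11 (2S,4S)-4-methylhexan-2-yl (1R,2R,5S)-5-(dimethoxymethyl)-2-hydroxy-2-methyl-3-oxocyclopentane-1-carboxylate
Conditions: chiral aminoindanol-derived N-pentafluorophenyl triazolium tetrafluoroborate (10 mol%, antipode matched to the 2R ketol), iPr2NEt (10 mol%), toluene, rt
Reagents that add atoms: none
Why: carbene-catalysed intramolecular crossed aldehyde–ketone benzoin reaction (5-exo closure of C-6–C-7) in which the triazolium selects the face of the acetyl carbonyl and sets the tertiary carbinol, while the β-keto ester centre epimerises under the basic conditions so that the ring should close with the ester trans to the acetal and to the methyl group, hence cis to the new hydroxyl (dynamic kinetic resolution).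

Step 6
Reactants: 11 (2S,4S)-4-methylhexan-2-yl (1R,2R,5S)-5-(dimethoxymethyl)-2-hydroxy-2-methyl-3-oxocyclopentane-1-carboxylate
Product: 13 (2S,4S)-4-methylhexan-2-yl (1R,2R,5R)-5-(dimethoxymethyl)-2-methyl-3-oxo-2,4-bis[(trimethylsilyl)oxy]cyclopentane-1-carboxylate (C-4 epimers), via bis-silyl enol ether 12 (not isolated)
Conditions: TMSOTf (2.5 equiv), Et3N, CH2Cl2, 0 °C; then mCPBA, NaHCO3, CH2Cl2/hexane, −15 °C
Reagents that add atoms: trimethylsilyl triflate C[Si](C)(C)OS(=O)(=O)C(F)(F)F; 3-chloroperbenzoic acid O=C(OO)c1cccc(Cl)c1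
Why: soft enolisation can only go toward C-4 because C-2 is quaternary, and Rubottom oxidation of the silyl enol ether (epoxidation, 1,4-silyl shift) places the silyloxy group there; the new centre is lost again in step 7 and needs no control.

Step 7
Reactants: 13 (2S,4S)-4-methylhexan-2-yl (1R,2R,5R)-5-(dimethoxymethyl)-2-methyl-3-oxo-2,4-bis[(trimethylsilyl)oxy]cyclopentane-1-carboxylate
Product: 15 (2S,4S)-4-methylhexan-2-yl (2R,3R,4R)-2-(dimethoxymethyl)-4-methyl-1,4,5-tris[(trimethylsilyl)oxy]bicyclo[3.1.0]hexane-3-carboxylate (both cyclopropane faces), via tris-silyloxy cyclopentene 14 (not isolated)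
Conditions: TMSOTf, Et3N, CH2Cl2, 0 °C; salts removed (pentane, Celite); then Et2Zn, CH2I2, CH2Cl2, 0 °C to rt
Reagents that add atoms: trimethylsilyl triflate C[Si](C)(C)OS(=O)(=O)C(F)(F)F; diiodomethane ICI
Why: a second soft enolisation gives the enediol bis-silyl ether, and Furukawa–Simmons–Smith cyclopropanation of this electron-rich alkene follows the precedent of acyloin-derived 1,2-bis(silyloxy)cycloalkenes; the facial selectivity does not matter because both bridgeheads are destroyed in step 8.

Step 8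
Reactants: 15 (2S,4S)-4-methylhexan-2-yl (2R,3R,4R)-2-(dimethoxymethyl)-4-methyl-1,4,5-tris[(trimethylsilyl)oxy]bicyclo[3.1.0]hexane-3-carboxylate
Product: 16 (2S,4S)-4-methylhexan-2-yl (1R,2R,6S)-6-(dimethoxymethyl)-2-methyl-3,5-dioxo-2-[(trimethylsilyl)oxy]cyclohexane-1-carboxylate
Conditions: FeCl3 (2.3 equiv), pyridine (1 equiv), DMF, 0 °C to rt; pH 7 buffer
Reagents that add atoms: none
Why: Ito–Saegusa oxidative ring enlargement: FeCl3 turns one cyclopropanol silyl ether into an iron(III) alkoxide, electron transfer gives the alkoxy radical, and β-scission of the bond shared by the three- and five-membered rings (C-6–C-4a) gives the ring-expanded β-keto radical at C-4a, which the second FeCl3 oxidises to the oxocarbenium ion that loses Me3SiCl to give the second carbonyl. The closest known reaction type is the FeCl3-induced conversion of acyloin-derived 1,2-bis(silyloxy)bicyclo[n.1.0]alkanes into the next-higher cycloalkane-1,3-diones. No ring is closed by a cyclisation: the six-membered ring (C-4a, C-5, C-6, C-7, C-8, C-8a) arises from the five-membered ring by cleavage of the zero-atom bridge, which inserts the cyclopropane CH2 as C-5 between C-6 and C-4a. No stereocentre is formed; the two bridgehead centres are destroyed, so both cyclopropane diastereomers converge on one dione, and C-7, C-8 and C-8a are spectators. The step needs cleavage of the internal rather than an external cyclopropane bond, and it must spare the tertiary silyl ether, the acetal and the β-silyloxy ester; the second silyloxy group (α-oxy-stabilised radical, same dione whichever oxygen reacts first) and strain release secure the former, and only a cyclopropanol is oxidised by iron(III) under these conditions.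

Step 9
Reactants: 16 (2S,4S)-4-methylhexan-2-yl (1R,2R,6S)-6-(dimethoxymethyl)-2-methyl-3,5-dioxo-2-[(trimethylsilyl)oxy]cyclohexane-1-carboxylate
Product: 17 (2S,4S)-4-methylhexan-2-yl (1R,2R,6R)-6-(dimethoxymethyl)-2-methyl-3-oxo-5-{[(trifluoromethyl)sulfonyl]oxy}-2-[(trimethylsilyl)oxy]cyclohex-4-ene-1-carboxylate
Conditions: PhNTf2, Et3N, DMAP (cat.), CH2Cl2, 0 °C
Reagents that add atoms: N-phenylbis(trifluoromethanesulfonimide) O=S(=O)(N(c1ccccc1)S(=O)(=O)C(F)(F)F)C(F)(F)F
Why: O-sulfonylation of the 1,3-dione enolate should occur at the oxygen remote from the quaternary silyloxy-bearing C-2, as in enol derivatisation of 4,4-disubstituted cyclohexane-1,3-diones, which leaves the C-3 ketone (C-6 of the target) next to the carbinol.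

Step 10
Reactants: 18 3-(trimethylsilyl)prop-2-ynal; 19 tert-butyl (triphenylphosphoranylidene)acetate
Product: 20 tert-butyl (2E)-5-(trimethylsilyl)pent-2-en-4-ynoate
Conditions: CH2Cl2, 0 °C to rt
Reagents that add atoms: none
Why: Wittig olefination with a stabilised ylide should give the (E)-enoate.

Step 11
Reactants: 20 tert-butyl (2E)-5-(trimethylsilyl)pent-2-en-4-ynoate
Product: 21 tert-butyl (2E)-pent-2-en-4-ynoate
Conditions: TBAF, AcOH (1:1), THF, 0 °C
Reagents that add atoms: none
Why: fluoride-induced protodesilylation of the alkynylsilane, buffered so that the enynoate is not attacked by a nucleophile.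

Step 12
Reactants: 17 (2S,4S)-4-methylhexan-2-yl (1R,2R,6R)-6-(dimethoxymethyl)-2-methyl-3-oxo-5-{[(trifluoromethyl)sulfonyl]oxy}-2-[(trimethylsilyl)oxy]cyclohex-4-ene-1-carboxylate; 21 tert-butyl (2E)-pent-2-en-4-ynoate
Product: 22 (2S,4S)-4-methylhexan-2-yl (1R,2R,6R)-5-[(3E)-5-tert-butoxy-5-oxopent-3-en-1-yn-1-yl]-6-(dimethoxymethyl)-2-methyl-3-oxo-2-[(trimethylsilyl)oxy]cyclohex-4-ene-1-carboxylate
Conditions: PdCl2(PPh3)2 (5 mol%), CuI (10 mol%), Et3N, THF, rt
Reagents that add atoms: none
Why: Sonogashira coupling of an activated β-(triflyloxy) enone with a terminal alkyne proceeds under mild amine conditions that spare the acetal, the silyl ether and both esters.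

Step 13
Reactants: 22 (2S,4S)-4-methylhexan-2-yl (1R,2R,6R)-5-[(3E)-5-tert-butoxy-5-oxopent-3-en-1-yn-1-yl]-6-(dimethoxymethyl)-2-methyl-3-oxo-2-[(trimethylsilyl)oxy]cyclohex-4-ene-1-carboxylate
Product: 24 (2S,4S)-4-methylhexan-2-yl (7R,8R)-3-[(1E)-3-tert-butoxy-3-oxoprop-1-en-1-yl]-7-hydroxy-7-methyl-6-oxo-7,8-dihydro-6H-isochromene-8-carboxylate, via formyl enynone 23 (not isolated)
Conditions: AuCl3 (5 mol%), TFA (3 equiv), MeCN/H2O (10:1), rt
Reagents that add atoms: water O
Why: aqueous acid unmasks the C-8a formyl group and removes the silyl ether, the aldehyde enolises into conjugation with the dienone (which erases the temporary C-8a centre), and gold(III)-promoted 6-endo-dig oxa-cyclisation of this enol onto the alkyne, the cycloisomerisation used for 2-benzopyrylium and azaphilone cores, followed by protodeauration gives the 6H-isochromen-6-one without touching C-7 or C-8.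

Step 14
Reactants: 24 (2S,4S)-4-methylhexan-2-yl (7R,8R)-3-[(1E)-3-tert-butoxy-3-oxoprop-1-en-1-yl]-7-hydroxy-7-methyl-6-oxo-7,8-dihydro-6H-isochromene-8-carboxylate
Product: 25 (2E)-3-[(7R,8R)-7-hydroxy-7-methyl-8-{[(2S,4S)-4-methylhexan-2-yl]oxycarbonyl}-6-oxo-7,8-dihydro-6H-isochromen-3-yl]prop-2-enoic acid
Conditions: TFA/CH2Cl2 (1:4), 0 °C to rt
Reagents that add atoms: none
Why: acidolysis of the tert-butyl ester by loss of isobutene should leave the secondary alkyl ester, the tertiary alcohol and the vinylogous ester intact and does not enolise C-8.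

**Compound list**

1 | (S)-1-bromo-2-methylbutane | CC[C@H](C)CBr | starting material
2 | N-methoxy-N-methylacetamide | CC(=O)N(C)OC | starting material
3 | (S)-(2-methylbutyl)magnesium bromide | CC[C@H](C)C[Mg]Br | intermediate
4 | (S)-4-methylhexan-2-one | CC[C@H](C)CC(C)=O | intermediate
5 | (2S,4S)-4-methylhexan-2-ol | CC[C@H](C)C[C@H](C)O | intermediate
6 | 2,2,6-trimethyl-4H-1,3-dioxin-4-one | CC1=CC(=O)OC(C)(C)O1 | starting material
7 | acetylketene | CC(=O)C=C=O | intermediate
8 | (2S,4S)-4-methylhexan-2-yl 3-oxobutanoate | CC[C@H](C)C[C@H](C)OC(=O)CC(C)=O | intermediate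
9 | (E)-4,4-dimethoxybut-2-enal | COC(OC)/C=C/C=O | starting material
10 | (2S,4S)-4-methylhexan-2-yl (3S)-2-acetyl-3-(dimethoxymethyl)-5-oxopentanoate (C-2 epimers) | CC[C@H](C)C[C@H](C)OC(=O)C(C(C)=O)[C@@H](C(OC)OC)CC=O | intermediate
11 | (2S,4S)-4-methylhexan-2-yl (1R,2R,5S)-5-(dimethoxymethyl)-2-hydroxy-2-methyl-3-oxocyclopentane-1-carboxylate | CC[C@H](C)C[C@H](C)OC(=O)[C@@H]1[C@@H](C(OC)OC)CC(=O)[C@]1(C)O | intermediate
12 | (2S,4S)-4-methylhexan-2-yl (1R,2R,5S)-5-(dimethoxymethyl)-2-methyl-2,3-bis[(trimethylsilyl)oxy]cyclopent-3-ene-1-carboxylate | CC[C@H](C)C[C@H](C)OC(=O)[C@@H]1[C@@H](C(OC)OC)C=C(O[Si](C)(C)C)[C@]1(C)O[Si](C)(C)C | intermediate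
13 | (2S,4S)-4-methylhexan-2-yl (1R,2R,5R)-5-(dimethoxymethyl)-2-methyl-3-oxo-2,4-bis[(trimethylsilyl)oxy]cyclopentane-1-carboxylate (C-4 epimers) | CC[C@H](C)C[C@H](C)OC(=O)[C@@H]1[C@@H](C(OC)OC)C(O[Si](C)(C)C)C(=O)[C@]1(C)O[Si](C)(C)C | intermediate
14 | (2S,4S)-4-methylhexan-2-yl (1R,2R,5R)-5-(dimethoxymethyl)-2-methyl-2,3,4-tris[(trimethylsilyl)oxy]cyclopent-3-ene-1-carboxylate | CC[C@H](C)C[C@H](C)OC(=O)[C@@H]1[C@@H](C(OC)OC)C(O[Si](C)(C)C)=C(O[Si](C)(C)C)[C@]1(C)O[Si](C)(C)C | intermediate
15 | (2S,4S)-4-methylhexan-2-yl (2R,3R,4R)-2-(dimethoxymethyl)-4-methyl-1,4,5-tris[(trimethylsilyl)oxy]bicyclo[3.1.0]hexane-3-carboxylate (both cyclopropane faces) | CC[C@H](C)C[C@H](C)OC(=O)[C@@H]1[C@@H](C(OC)OC)C2(O[Si](C)(C)C)CC2(O[Si](C)(C)C)[C@]1(C)O[Si](C)(C)C | intermediate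
16 | (2S,4S)-4-methylhexan-2-yl (1R,2R,6S)-6-(dimethoxymethyl)-2-methyl-3,5-dioxo-2-[(trimethylsilyl)oxy]cyclohexane-1-carboxylate | CC[C@H](C)C[C@H](C)OC(=O)[C@@H]1[C@@H](C(OC)OC)C(=O)CC(=O)[C@]1(C)O[Si](C)(C)C | intermediate
17 | (2S,4S)-4-methylhexan-2-yl (1R,2R,6R)-6-(dimethoxymethyl)-2-methyl-3-oxo-5-{[(trifluoromethyl)sulfonyl]oxy}-2-[(trimethylsilyl)oxy]cyclohex-4-ene-1-carboxylate | CC[C@H](C)C[C@H](C)OC(=O)[C@@H]1[C@@H](C(OC)OC)C(OS(=O)(=O)C(F)(F)F)=CC(=O)[C@]1(C)O[Si](C)(C)C | intermediate
18 | 3-(trimethylsilyl)prop-2-ynal | C[Si](C)(C)C#CC=O | starting material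
19 | tert-butyl (triphenylphosphoranylidene)acetate | CC(C)(C)OC(=O)C=P(c1ccccc1)(c1ccccc1)c1ccccc1 | starting material
20 | tert-butyl (2E)-5-(trimethylsilyl)pent-2-en-4-ynoate | C[Si](C)(C)C#C/C=C/C(=O)OC(C)(C)C | intermediate
21 | tert-butyl (2E)-pent-2-en-4-ynoate | C#C/C=C/C(=O)OC(C)(C)C | intermediate
22 | (2S,4S)-4-methylhexan-2-yl (1R,2R,6R)-5-[(3E)-5-tert-butoxy-5-oxopent-3-en-1-yn-1-yl]-6-(dimethoxymethyl)-2-methyl-3-oxo-2-[(trimethylsilyl)oxy]cyclohex-4-ene-1-carboxylate | CC[C@H](C)C[C@H](C)OC(=O)[C@@H]1[C@@H](C(OC)OC)C(C#C/C=C/C(=O)OC(C)(C)C)=CC(=O)[C@]1(C)O[Si](C)(C)C | intermediate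
23 | (2S,4S)-4-methylhexan-2-yl (1R,2R,6R)-5-[(3E)-5-tert-butoxy-5-oxopent-3-en-1-yn-1-yl]-6-formyl-2-hydroxy-2-methyl-3-oxocyclohex-4-ene-1-carboxylate | CC[C@H](C)C[C@H](C)OC(=O)[C@@H]1[C@@H](C=O)C(C#C/C=C/C(=O)OC(C)(C)C)=CC(=O)[C@]1(C)O | intermediate
24 | (2S,4S)-4-methylhexan-2-yl (7R,8R)-3-[(1E)-3-tert-butoxy-3-oxoprop-1-en-1-yl]-7-hydroxy-7-methyl-6-oxo-7,8-dihydro-6H-isochromene-8-carboxylate | CC[C@H](C)C[C@H](C)OC(=O)[C@@H]1C2=COC(/C=C/C(=O)OC(C)(C)C)=CC2=CC(=O)[C@]1(C)O | intermediate
25 | (2E)-3-[(7R,8R)-7-hydroxy-7-methyl-8-{[(2S,4S)-4-methylhexan-2-yl]oxycarbonyl}-6-oxo-7,8-dihydro-6H-isochromen-3-yl]prop-2-enoic acid | CC[C@H](C)C[C@H](C)OC(=O)[C@@H]1C2=COC(/C=C/C(=O)O)=CC2=CC(=O)[C@]1(C)O | target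

**Count and risks**

Total steps: 14. Longest linear sequence: 12 (steps 1–9 and 12–14).

Steps most likely to fail:

1. Step 5. The carbene may add poorly to the enolisable β-keto ester ketone (the substrate rests as enolate or hemiacetal), base-induced aldol condensation to a cyclohexenone may compete, and control of the carbonyl face or of the epimerising ester centre may be poor.

2. Step 8. The Lewis-acidic iron salt may cleave the dimethyl acetal or the silyl ethers before the oxidation, or an external cyclopropane bond may break and give a methyl-branched cyclopentanedione instead of the ring-expanded dione. Fallback: setting out from 13, a Lewis acid-promoted homologation of the ketone with trimethylsilyldiazomethane (BF3·OEt2, CH2Cl2, −78 °C, then protodesilylation on work-up), with migration of the less substituted C-4, should give (2S,4S)-4-methylhexan-2-yl (1R,2R,6R)-6-(dimethoxymethyl)-2-methyl-3-oxo-2,5-bis[(trimethylsilyl)oxy]cyclohexane-1-carboxylate F1. Removal of the secondary silyl ether (PPTS, MeOH, 0 °C) gives (2S,4S)-4-methylhexan-2-yl (1R,2R,6R)-6-(dimethoxymethyl)-5-hydroxy-2-methyl-3-oxo-2-[(trimethylsilyl)oxy]cyclohexane-1-carboxylate F2, and Dess–Martin oxidation returns to the route at 16.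

3. Step 13. The enol oxygen may attack the other alkyne carbon (5-exo closure toward an alkylidene furan, favoured by the acrylate as acceptor), or the tertiary β-hydroxy ester may dehydrate under the acid. Fallback: setting out from 22, conjugate addition of pyrrolidine (THF, rt) to the ynenone at the alkyne carbon remote from the ring fixes the position of the heteroatom and should give the dienaminone (2S,4S)-4-methylhexan-2-yl (1R,2R,6R)-5-[(3E)-5-tert-butoxy-5-oxo-2-(pyrrolidin-1-yl)penta-1,3-dien-1-yl]-6-(dimethoxymethyl)-2-methyl-3-oxo-2-[(trimethylsilyl)oxy]cyclohex-4-ene-1-carboxylate F3. Aqueous acetic acid then hydrolyses the acetal and the silyl ether, and the hydroxymethylene oxygen displaces pyrrolidine by addition–elimination (pyrylium-type closure without a metal), which returns to the route at 24.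

**Further compounds**

F1 | step 8 | (2S,4S)-4-methylhexan-2-yl (1R,2R,6R)-6-(dimethoxymethyl)-2-methyl-3-oxo-2,5-bis[(trimethylsilyl)oxy]cyclohexane-1-carboxylate (C-5 epimers) | CC[C@H](C)C[C@H](C)OC(=O)[C@@H]1[C@@H](C(OC)OC)C(O[Si](C)(C)C)CC(=O)[C@]1(C)O[Si](C)(C)C
F2 | step 8 | (2S,4S)-4-methylhexan-2-yl (1R,2R,6R)-6-(dimethoxymethyl)-5-hydroxy-2-methyl-3-oxo-2-[(trimethylsilyl)oxy]cyclohexane-1-carboxylate (C-5 epimers) | CC[C@H](C)C[C@H](C)OC(=O)[C@@H]1[C@@H](C(OC)OC)C(O)CC(=O)[C@]1(C)O[Si](C)(C)C
F3 | step 13 | (2S,4S)-4-methylhexan-2-yl (1R,2R,6R)-5-[(3E)-5-tert-butoxy-5-oxo-2-(pyrrolidin-1-yl)penta-1,3-dien-1-yl]-6-(dimethoxymethyl)-2-methyl-3-oxo-2-[(trimethylsilyl)oxy]cyclohex-4-ene-1-carboxylate | CC[C@H](C)C[C@H](C)OC(=O)[C@@H]1[C@@H](C(OC)OC)C(C=C(N2CCCC2)/C=C/C(=O)OC(C)(C)C)=CC(=O)[C@]1(C)O[Si](C)(C)C
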